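**Retrosynthetic overview**
- Target ⇒ fluoride cleavage of a 2-(trimethylsilyl)ethyl ester; the C4–O ester bond ⇒ Yamaguchi coupling of a 1,4-diol enal core with (2E,4E,6E)-octatrienoic acid (from sorbaldehyde and malonic acid).
- Core oxygenation ⇒ three events on the convex face of a cis-decalin: C4–OH by vinylogous Rubottom oxidation of the enal, C2–CHO by carbonylation of the C2 enol triflate, C1–OH by hydroxylation of a β-keto ester enol.
- cis-Decalin β-keto ester ⇒ one enantioselective, Brønsted-acid-catalysed, proton-initiated bicyclisation of an acyclic (Z)-dienyl β-keto ester; ring A closes first and ring B second in the same cascade.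
- Acyclic keto ester ⇒ nerylacetone and dimethyl carbonate (Claisen condensation).

Assumption: the target is made as the drawn open hydroxy acid–aldehyde, (1R,4R,4aR,8aS), a cis-fused decalin with 8a-Me, 4a-H, 4-acyloxy and 1-OH all on one face; its lactol ring tautomer is not treated separately.
Locants are naphthalene locants (C1 carboxyl, C2 formyl, C4 acyloxy, C5 gem-dimethyl, C8a methyl); ring A = C4a, C5–C8, C8a; ring B = C1–C4, C4a, C8a.

**Step 1**
Reactants: 1 nerylacetone ((5Z)-6,10-dimethylundeca-5,9-dien-2-one); 2 dimethyl carbonate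
Product: 3 methyl (6Z)-7,11-dimethyl-3-oxododeca-6,10-dienoate
Conditions: NaH (2.2 equiv), dimethyl carbonate (5 equiv), THF, reflux; then 1 M HCl
Reagents that add atoms: none
Why: Crossed Claisen condensation (carbomethoxylation) at the methyl side of the ketone, driven by formation of the sodium enolate of the β-keto ester; the Z alkene is untouched.

**Step 2**
Reactants: 3 methyl (6Z)-7,11-dimethyl-3-oxododeca-6,10-dienoate
Product: 4 methyl (4aR,8aS)-5,5,8a-trimethyl-2-oxodecahydronaphthalene-1-carboxylate (cis-fused; C1 epimers and enol)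
Conditions: (S,S)-IDPi (chiral imidodiphosphorimidate Brønsted acid from two 3,3'-diaryl-1,1'-bi-2-naphthol units with N-SO2CF3 groups, 3 mol %), (CF3)3COH–CH2Cl2 1:1, −30 °C, 72 h
Reagents that add atoms: none
Why: Proposed new method: the confined chiral acid protonates the terminal trisubstituted alkene while its anion hydrogen-bonds the β-keto ester enol, the tertiary cation is captured by the Z alkene (ring A) and the new C8a cation by the enol carbon (ring B); anti addition across a Z alkene forces the cis fusion (8a-Me and 4a-H syn) and the chiral pocket selects the alkene face, so C4a and C8a are set together as 4aR,8aS (the mirror-image catalyst is used if the sense proves opposite); closest known reaction type: confined-acid-catalysed protonative cyclisation of alcohol-terminated (E)-polyenes in fluorinated alcohols, and tin tetrachloride-promoted cyclisation of polyene β-keto esters.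

**Step 3**
Reactants: 4 methyl (4aR,8aS)-5,5,8a-trimethyl-2-oxodecahydronaphthalene-1-carboxylate; 5 2-(trimethylsilyl)ethanol
Product: 6 2-(trimethylsilyl)ethyl (4aR,8aS)-5,5,8a-trimethyl-2-oxodecahydronaphthalene-1-carboxylate
Conditions: 5 (3 equiv), 4-(dimethylamino)pyridine (DMAP, 0.2 equiv), toluene, reflux, 4 Å sieves
Reagents that add atoms: none
Why: β-Keto ester transesterification through the acyl ketene with removal of methanol installs an ester that fluoride can later cleave at the alkyl–oxygen bond, needed because the C1 carboxyl becomes too hindered to saponify beside a trienoate; C4a and C8a are untouched.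

**Step 4**
Reactants: 6 2-(trimethylsilyl)ethyl (4aR,8aS)-5,5,8a-trimethyl-2-oxodecahydronaphthalene-1-carboxylate
Product: 8 2-(trimethylsilyl)ethyl (1R,4aR,8aS)-5,5,8a-trimethyl-2-oxo-1-[(trimethylsilyl)oxy]decahydronaphthalene-1-carboxylate, via 1-hydroxy keto ester 7 (not isolated)
Conditions: dimethyldioxirane (1.2 equiv), acetone, 0 °C; evaporate; Me3SiOTf (1.5 equiv), 2,6-lutidine (2.5 equiv), CH2Cl2, −78 to −20 °C
Reagents that add atoms: dimethyldioxirane, CC1(C)OO1; trimethylsilyl trifluoromethanesulfonate, C[Si](C)(C)OS(=O)(=O)C(F)(F)F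
Why: Dioxirane hydroxylation of the β-keto ester enol (Rubottom-type) occurs on the convex face of the cis-decalin, because the C8 methylene of ring A lies axially under ring B, giving 1R (OH syn to 8a-Me); silylation in the same flask protects the tertiary alcohol for the enolisation in step 5.

**Step 5**
Reactants: 8 2-(trimethylsilyl)ethyl (1R,4aR,8aS)-5,5,8a-trimethyl-2-oxo-1-[(trimethylsilyl)oxy]decahydronaphthalene-1-carboxylate
Product: 9 2-(trimethylsilyl)ethyl (1R,4aR,8aS)-5,5,8a-trimethyl-2-{[(trifluoromethyl)sulfonyl]oxy}-1-[(trimethylsilyl)oxy]-1,4,4a,5,6,7,8,8a-octahydronaphthalene-1-carboxylate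
Conditions: KN(SiMe3)2 (1.2 equiv), THF, −78 °C; PhNTf2 (1.3 equiv), −78 to 0 °C; aq. NH4Cl
Reagents that add atoms: N-phenylbis(trifluoromethanesulfonimide), O=S(=O)(N(c1ccccc1)S(=O)(=O)C(F)(F)F)C(F)(F)F
Why: Kinetic enolate O-triflation; only C3 carries α-hydrogens (C1 is quaternary), so the enol triflate can only form between C2 and C3.

**Step 6**
Reactants: 9 the enol triflate from step 5
Product: 10 2-(trimethylsilyl)ethyl (1R,4aR,8aS)-2-formyl-5,5,8a-trimethyl-1-[(trimethylsilyl)oxy]-1,4,4a,5,6,7,8,8a-octahydronaphthalene-1-carboxylate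
Conditions: Pd(OAc)2 (5 mol %), 1,3-bis(diphenylphosphino)propane (5 mol %), CO (1 atm), Et3SiH (2 equiv, slow addition), Et3N (2.5 equiv), DMF, 70 °C
Reagents that add atoms: carbon monoxide, [C-]#[O+]
Why: Palladium-catalysed reductive carbonylation (formylation) of the enol triflate: oxidative addition to zerovalent palladium, CO insertion and hydride transfer from the silane give the C2 enal without touching a stereocentre.

**Step 7**
Reactants: 10 the enal from step 6
Product: 12 2-(trimethylsilyl)ethyl (1R,4R,4aR,8aS)-2-formyl-1,4-dihydroxy-5,5,8a-trimethyl-1,4,4a,5,6,7,8,8a-octahydronaphthalene-1-carboxylate, via silyl dienol ether 11 (not isolated)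
Conditions: Me3SiOTf (1.3 equiv), Et3N (2.5 equiv), CH2Cl2, 0 °C; filter, concentrate; dimethyldioxirane (1.1 equiv), acetone–CH2Cl2, −78 to −30 °C; 1 M HCl, THF, 0 °C to rt
Reagents that add atoms: trimethylsilyl trifluoromethanesulfonate, C[Si](C)(C)OS(=O)(=O)C(F)(F)F (silyl groups of 11 only); dimethyldioxirane, CC1(C)OO1
Why: Vinylogous Rubottom oxidation: soft γ-enolisation gives the 1-silyloxy-1,3-diene, the dioxirane epoxidises its distal C3=C4 bond from the convex face and the epoxide collapses to the γ-hydroxy enal, setting C4 as R (OH syn to 4a-H and 8a-Me); aqueous acid removes both silyl groups.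

**Step 8**
Reactants: 13 (2E,4E)-hexa-2,4-dienal (sorbaldehyde); 14 malonic acid
Product: 15 (2E,4E,6E)-octa-2,4,6-trienoic acid
Conditions: pyridine, piperidine (cat.), 90 °C; then aq. HCl
Reagents that add atoms: none
Why: Knoevenagel–Doebner condensation with decarboxylation gives the new 2E alkene, and the E,E-diene of sorbaldehyde is carried through.

**Step 9**
Reactants: 12 the diol enal from step 7; 15 (2E,4E,6E)-octa-2,4,6-trienoic acid
Product: 17 2-(trimethylsilyl)ethyl (1R,4R,4aR,8aS)-2-formyl-1-hydroxy-5,5,8a-trimethyl-4-{[(2E,4E,6E)-octa-2,4,6-trienoyl]oxy}-1,4,4a,5,6,7,8,8a-octahydronaphthalene-1-carboxylate, via Yamaguchi mixed anhydride 16 (not isolated)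
Conditions: 15 (1.5 equiv), 2,4,6-trichlorobenzoyl chloride (1.5 equiv), Et3N (3 equiv), THF, rt; then 12, DMAP (2 equiv), toluene, rt
Reagents that add atoms: 2,4,6-trichlorobenzoyl chloride, O=C(Cl)c1c(Cl)cc(Cl)cc1Cl (its atoms stay in 16 only)
Why: Yamaguchi esterification: DMAP carries the trienoyl group from the mixed anhydride to the secondary allylic hydroxyl with retention at C4, while the tertiary α-hydroxy ester hydroxyl is too hindered to react.

**Step 10**
Reactants: 17 the trienoate 2-(trimethylsilyl)ethyl ester from step 9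
Product: 18 (1R,4R,4aR,8aS)-2-formyl-1-hydroxy-5,5,8a-trimethyl-4-{[(2E,4E,6E)-octa-2,4,6-trienoyl]oxy}-1,4,4a,5,6,7,8,8a-octahydronaphthalene-1-carboxylic acid
Conditions: Bu4NF (3 equiv), AcOH (3 equiv), THF, 0 °C to rt; pH 4 buffer
Reagents that add atoms: none
Why: Fluoride-triggered β-elimination of the 2-(trimethylsilyl)ethyl ester cleaves the alkyl–oxygen bond remote from the hindered carbonyl, freeing the acid without touching the trienoate, the enal or any stereocentre.

**Compound list**
1 | nerylacetone, (5Z)-6,10-dimethylundeca-5,9-dien-2-one | CC(=O)CC/C=C(/C)CCC=C(C)C | starting material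
2 | dimethyl carbonate | COC(=O)OC | starting material
3 | methyl (6Z)-7,11-dimethyl-3-oxododeca-6,10-dienoate | COC(=O)CC(=O)CC/C=C(/C)CCC=C(C)C | intermediate
4 | methyl (4aR,8aS)-5,5,8a-trimethyl-2-oxodecahydronaphthalene-1-carboxylate (cis-fused; C1 epimers and enol) | C1CC(=O)C(C(=O)OC)[C@@]2(C)CCCC(C)(C)[C@@H]12 | intermediate
5 | 2-(trimethylsilyl)ethanol | C[Si](C)(C)CCO | starting material
6 | 2-(trimethylsilyl)ethyl (4aR,8aS)-5,5,8a-trimethyl-2-oxodecahydronaphthalene-1-carboxylate (C1 epimers and enol) | C1CC(=O)C(C(=O)OCC[Si](C)(C)C)[C@@]2(C)CCCC(C)(C)[C@@H]12 | intermediate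
7 | 2-(trimethylsilyl)ethyl (1R,4aR,8aS)-1-hydroxy-5,5,8a-trimethyl-2-oxodecahydronaphthalene-1-carboxylate | C1CC(=O)[C@@](O)(C(=O)OCC[Si](C)(C)C)[C@@]2(C)CCCC(C)(C)[C@@H]12 | intermediate (not isolated)
8 | 2-(trimethylsilyl)ethyl (1R,4aR,8aS)-5,5,8a-trimethyl-2-oxo-1-[(trimethylsilyl)oxy]decahydronaphthalene-1-carboxylate | C1CC(=O)[C@@](O[Si](C)(C)C)(C(=O)OCC[Si](C)(C)C)[C@@]2(C)CCCC(C)(C)[C@@H]12 | intermediate
9 | 2-(trimethylsilyl)ethyl (1R,4aR,8aS)-5,5,8a-trimethyl-2-{[(trifluoromethyl)sulfonyl]oxy}-1-[(trimethylsilyl)oxy]-1,4,4a,5,6,7,8,8a-octahydronaphthalene-1-carboxylate | C1C=C(OS(=O)(=O)C(F)(F)F)[C@@](O[Si](C)(C)C)(C(=O)OCC[Si](C)(C)C)[C@@]2(C)CCCC(C)(C)[C@@H]12 | intermediate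
10 | 2-(trimethylsilyl)ethyl (1R,4aR,8aS)-2-formyl-5,5,8a-trimethyl-1-[(trimethylsilyl)oxy]-1,4,4a,5,6,7,8,8a-octahydronaphthalene-1-carboxylate | C1C=C(C=O)[C@@](O[Si](C)(C)C)(C(=O)OCC[Si](C)(C)C)[C@@]2(C)CCCC(C)(C)[C@@H]12 | intermediate
11 | 2-(trimethylsilyl)ethyl (1R,4aR,8aS)-5,5,8a-trimethyl-1-[(trimethylsilyl)oxy]-2-{[(trimethylsilyl)oxy]methylidene}-1,2,4a,5,6,7,8,8a-octahydronaphthalene-1-carboxylate (exocyclic alkene geometry not defined) | C1=CC(=CO[Si](C)(C)C)[C@@](O[Si](C)(C)C)(C(=O)OCC[Si](C)(C)C)[C@@]2(C)CCCC(C)(C)[C@@H]12 | intermediate (not isolated)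
12 | 2-(trimethylsilyl)ethyl (1R,4R,4aR,8aS)-2-formyl-1,4-dihydroxy-5,5,8a-trimethyl-1,4,4a,5,6,7,8,8a-octahydronaphthalene-1-carboxylate | O[C@@H]1C=C(C=O)[C@@](O)(C(=O)OCC[Si](C)(C)C)[C@@]2(C)CCCC(C)(C)[C@@H]12 | intermediate
13 | (2E,4E)-hexa-2,4-dienal (sorbaldehyde) | C/C=C/C=C/C=O | starting material
14 | malonic acid | OC(=O)CC(=O)O | starting material
15 | (2E,4E,6E)-octa-2,4,6-trienoic acid | C/C=C/C=C/C=C/C(=O)O | intermediate
16 | (2E,4E,6E)-octa-2,4,6-trienoic 2,4,6-trichlorobenzoic anhydride | C/C=C/C=C/C=C/C(=O)OC(=O)c1c(Cl)cc(Cl)cc1Cl | intermediate (not isolated)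
17 | 2-(trimethylsilyl)ethyl (1R,4R,4aR,8aS)-2-formyl-1-hydroxy-5,5,8a-trimethyl-4-{[(2E,4E,6E)-octa-2,4,6-trienoyl]oxy}-1,4,4a,5,6,7,8,8a-octahydronaphthalene-1-carboxylate | C/C=C/C=C/C=C/C(=O)O[C@@H]1C=C(C=O)[C@@](O)(C(=O)OCC[Si](C)(C)C)[C@@]2(C)CCCC(C)(C)[C@@H]12 | intermediate
18 | (1R,4R,4aR,8aS)-2-formyl-1-hydroxy-5,5,8a-trimethyl-4-{[(2E,4E,6E)-octa-2,4,6-trienoyl]oxy}-1,4,4a,5,6,7,8,8a-octahydronaphthalene-1-carboxylic acid | C/C=C/C=C/C=C/C(=O)O[C@@H]1C=C(C=O)[C@@](O)(C(=O)O)[C@@]2(C)CCCC(C)(C)[C@@H]12 | target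

**Step count and risks**
Total step count: 10. Longest linear sequence: 9 steps (steps 1–7, 9, 10); step 8 is a one-step side branch.

Three steps most likely to fail:

Step 2 (the proposed new reaction). The risks are closure through the enol oxygen to a bicyclic enol ether instead of through carbon, incomplete cis selectivity, and low enantioselectivity. Fallback with known chemistry: set out from 3 and cyclise with SnCl4 (CH2Cl2, −78 to 0 °C), the long-established Lewis-acid cyclisation of polyene β-keto esters, in which a Z central alkene gives the cis-decalin. This gives 4 as a racemate, that is, together with its mirror image methyl (4aS,8aR)-5,5,8a-trimethyl-2-oxodecahydronaphthalene-1-carboxylate F1. Preparative chromatography on a chiral stationary phase removes F1 and the route is rejoined at 4.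

Step 6. The enol triflate sits beside a quaternary carbon, and direct reduction to the alkene can outrun CO insertion. Fallback: set out from 9 and run a Stille coupling with (tributylstannyl)methanol (Pd(PPh3)4, LiCl, dioxane, 100 °C) to give the allylic alcohol 2-(trimethylsilyl)ethyl (1R,4aR,8aS)-2-(hydroxymethyl)-5,5,8a-trimethyl-1-[(trimethylsilyl)oxy]-1,4,4a,5,6,7,8,8a-octahydronaphthalene-1-carboxylate F2. Oxidation with MnO2 (CH2Cl2, rt) rejoins the route at 10.

Step 7. The dioxirane may attack the α carbon of the dienol ether instead of the γ carbon, or the wrong face. Fallback: set out from 10 and use a direct Riley allylic hydroxylation (SeO2 0.5 equiv, t-BuOOH, CH2Cl2, rt; ene reaction and [2,3]-shift on the convex face). This gives 2-(trimethylsilyl)ethyl (1R,4R,4aR,8aS)-2-formyl-4-hydroxy-5,5,8a-trimethyl-1-[(trimethylsilyl)oxy]-1,4,4a,5,6,7,8,8a-octahydronaphthalene-1-carboxylate F3. 1 M HCl in THF then removes the silyl ether and rejoins the route at 12.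

**Further compounds**
F1 | step 2 | methyl (4aS,8aR)-5,5,8a-trimethyl-2-oxodecahydronaphthalene-1-carboxylate (mirror image of 4) | C1CC(=O)C(C(=O)OC)[C@]2(C)CCCC(C)(C)[C@H]12
F2 | step 6 | 2-(trimethylsilyl)ethyl (1R,4aR,8aS)-2-(hydroxymethyl)-5,5,8a-trimethyl-1-[(trimethylsilyl)oxy]-1,4,4a,5,6,7,8,8a-octahydronaphthalene-1-carboxylate | C1C=C(CO)[C@@](O[Si](C)(C)C)(C(=O)OCC[Si](C)(C)C)[C@@]2(C)CCCC(C)(C)[C@@H]12
F3 | step 7 | 2-(trimethylsilyl)ethyl (1R,4R,4aR,8aS)-2-formyl-4-hydroxy-5,5,8a-trimethyl-1-[(trimethylsilyl)oxy]-1,4,4a,5,6,7,8,8a-octahydronaphthalene-1-carboxylate | O[C@@H]1C=C(C=O)[C@@](O[Si](C)(C)C)(C(=O)OCC[Si](C)(C)C)[C@@]2(C)CCCC(C)(C)[C@@H]12
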